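The route rests on delivering the angular methyl C20 as a CH2 bridge. The quaternary ring-fusion carbon C10 carries C20 cis to the C1 oxygen of ring A and next to C9 of ring B, so a free C1 hydroxyl can steer a zinc carbenoid onto a C9=C10 alkene. In one operation the cyclopropanation forms C10–C20 and C9–C20, closes the three-membered ring and fixes C10 relative to C1, C4 and C5. The precursor is a bicyclic allylic alcohol with free C1–OH, a trisubstituted C9=C10 alkene, a C8 silyl ether on the opposite face, and the C4 methyl/ester pair and H5 already in place. Reductive opening of the derived C8 cyclopropyl ketone later turns the bridge into C20 and hands over a C9 enolate.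

Key step: step 12

Remarks on the chemistry:
- Atom numbers follow the labdane skeleton of the target: ring A = C1–C5 and C10, ring B = C5–C10, side chain C11–C16, C17 = exocyclic CH2 on C8, C18 = methyl and C19 = ester carbon on C4, C20 = methyl on C10. In the target O1, C19, C20 and C11 lie on one face; H5, H9 and C18 lie on the other.
- An arylacetate does not carry the C4 methyl (C18), so it is added by α-methylation before the Michael step. The quaternary C4 is made racemic in step 2 and becomes single-enantiomer material in step 4. C19 is a free acid only during the arene reduction.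
- Assumption: RuCl(p-cymene)[(S,S)-TsDPEN] gives the (S)-carbinol from 7 as it does from 1-tetralone; if the sense were reversed, the (R,R) catalyst would be used.

Step 1
Reactants: 1 methyl 2-(4-methoxyphenyl)acetate
Product: 2 methyl 2-(4-methoxyphenyl)propanoate (racemic)
Conditions: LiN(iPr)2, THF, −78 °C; MeI, −78 → 0 °C
Reagents that add atoms: iodomethane, CI
Why: Ester enolate alkylation (SN2) supplies the C4 methyl C18, and one equivalent of base at low temperature should keep it to monomethylation.

Step 2
Reactants: 2 methyl 2-(4-methoxyphenyl)propanoate; 3 tert-butyl acrylate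
Product: 4 5-tert-butyl 1-methyl 2-(4-methoxyphenyl)-2-methylpentanedioate (racemic)
Conditions: KOtBu (0.1 equiv), t-BuOH/THF, 0 → 25 °C
Reagents that add atoms: none
Why: Base-catalysed Michael addition of the only acidic C–H builds the quaternary C4 and attaches C3–C1 as a differentiated tert-butyl ester; the centre forms racemic and is sorted in step 4.

Step 3
Reactants: 4 5-tert-butyl 1-methyl 2-(4-methoxyphenyl)-2-methylpentanedioate
Product: 7 methyl 6-methoxy-1-methyl-4-oxo-1,2,3,4-tetrahydronaphthalene-1-carboxylate (racemic tetralone), via carboxylic acid 5 (not isolated), via acid chloride 6 (not isolated)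
Conditions: CF3CO2H, CH2Cl2, 25 °C; evaporate; (COCl)2, DMF (cat.), CH2Cl2, 25 °C; then AlCl3, 0 °C
Reagents that add atoms: none
Why: Acidolysis of the tert-butyl ester and intramolecular Friedel–Crafts acylation ortho to the quaternary carbon (the closure used for 7-methoxy-1-tetralone) form ring A, while the hindered C19 methyl ester cannot cyclise and stays intact.

Step 4
Reactants: 7 methyl 6-methoxy-1-methyl-4-oxo-1,2,3,4-tetrahydronaphthalene-1-carboxylate (racemic)
Product: 8 methyl (1R,4S)-4-hydroxy-6-methoxy-1-methyl-1,2,3,4-tetrahydronaphthalene-1-carboxylate (hydroxyl cis to the ester)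
Conditions: RuCl(p-cymene)[(S,S)-TsDPEN] (1 mol%), HCO2H/Et3N (5:2), 30 °C; chromatography to remove the trans alcohol
Reagents that add atoms: none
Why: Noyori–Ikariya asymmetric transfer hydrogenation should set C1 as S by catalyst control in both antipodes of 7, so the racemate becomes two separable diastereomers and the cis alcohol, which alone has 4R, is kept (at most half of the material).

Step 5
Reactants: 8 methyl (1R,4S)-4-hydroxy-6-methoxy-1-methyl-1,2,3,4-tetrahydronaphthalene-1-carboxylate
Product: 9 (1R,4S)-4-hydroxy-6-methoxy-1-methyl-1,2,3,4-tetrahydronaphthalene-1-carboxylic acid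
Conditions: KOH, MeOH/H2O, 70 °C; then 1 M HCl, 0 °C, to pH 4
Reagents that add atoms: potassium hydroxide, [K+].[OH-]
Why: Saponification, assisted by the cis-disposed alkoxide, gives the acid because a carboxylate, unlike an ester, survives the dissolving-metal reduction that follows.

Step 6
Reactants: 9 (1R,4S)-4-hydroxy-6-methoxy-1-methyl-1,2,3,4-tetrahydronaphthalene-1-carboxylic acid
Product: 11 (1R,4S,8aS)-4-hydroxy-1-methyl-6-oxo-1,2,3,4,6,7,8,8a-octahydronaphthalene-1-carboxylic acid (C8 enone with C9=C10; H5 trans to O1 and to C19), via dienol ether 10 (not isolated)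
Conditions: n-BuLi (2.0 equiv), THF, −78 °C; Li, NH3(l), t-BuOH, −78 → −33 °C; NH4Cl; then 2 M HCl, THF, 25 °C
Reagents that add atoms: water, O
Why: Birch reduction of the anisole ring (benzylic oxygen and acid held as lithium alkoxide and carboxylate) gives the 2,5-dihydroanisole, and acid hydrolysis with conjugation gives the C8 enone; C5 is set by reversible γ-protonation under thermodynamic control, which is expected to favour, only moderately, H5 trans to the C19 carboxyl that then sits axial on ring A.

Step 7
Reactants: 11 (1R,4S,8aS)-4-hydroxy-1-methyl-6-oxo-1,2,3,4,6,7,8,8a-octahydronaphthalene-1-carboxylic acid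
Product: 12 methyl (1R,4S,8aS)-4-hydroxy-1-methyl-6-oxo-1,2,3,4,6,7,8,8a-octahydronaphthalene-1-carboxylate
Conditions: MeI, KHCO3, DMF, 25 °C
Reagents that add atoms: iodomethane, CI
Why: SN2 O-alkylation of the carboxylate restores the C19 methyl ester under conditions too mild for the γ-hydroxy enone; the C5 epimer is separated here and returned to acid equilibration.

Step 8
Reactants: 12 methyl (1R,4S,8aS)-4-hydroxy-1-methyl-6-oxo-1,2,3,4,6,7,8,8a-octahydronaphthalene-1-carboxylate
Product: 13 methyl (1R,4S,8aS)-4-acetoxy-1-methyl-6-oxo-1,2,3,4,6,7,8,8a-octahydronaphthalene-1-carboxylate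
Conditions: Ac2O, pyridine, DMAP (cat.), CH2Cl2, 0 → 25 °C
Reagents that add atoms: acetic anhydride, CC(=O)OC(C)=O
Why: Acylation masks the C1 hydroxyl so that the C8 oxygen can be generated and silylated without competition.

Step 9
Reactants: 13 methyl (1R,4S,8aS)-4-acetoxy-1-methyl-6-oxo-1,2,3,4,6,7,8,8a-octahydronaphthalene-1-carboxylate
Product: 14 methyl (1R,4S,6S,8aS)-4-acetoxy-6-hydroxy-1-methyl-1,2,3,4,6,7,8,8a-octahydronaphthalene-1-carboxylate
Conditions: NaBH4, CeCl3·7H2O, MeOH, −78 → −40 °C
Reagents that add atoms: none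
Why: Luche 1,2-reduction by axial hydride attack should give the pseudo-equatorial C8 alcohol cis to H5, on the face opposite to O1 (this centre is erased in step 15).

Step 10
Reactants: 14 methyl (1R,4S,6S,8aS)-4-acetoxy-6-hydroxy-1-methyl-1,2,3,4,6,7,8,8a-octahydronaphthalene-1-carboxylate
Product: 15 methyl (1R,4S,6S,8aS)-4-acetoxy-1-methyl-6-(triethylsilyloxy)-1,2,3,4,6,7,8,8a-octahydronaphthalene-1-carboxylate
Conditions: Et3SiCl, imidazole, DMF, 0 °C
Reagents that add atoms: chlorotriethylsilane, CC[Si](Cl)(CC)CC
Why: Silylation of the only free hydroxyl places a bulky, non-coordinating ether on the face opposite to O1.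

Step 11
Reactants: 15 methyl (1R,4S,6S,8aS)-4-acetoxy-1-methyl-6-(triethylsilyloxy)-1,2,3,4,6,7,8,8a-octahydronaphthalene-1-carboxylate
Product: 16 methyl (1R,4S,6S,8aS)-4-hydroxy-1-methyl-6-(triethylsilyloxy)-1,2,3,4,6,7,8,8a-octahydronaphthalene-1-carboxylate (C1 allylic alcohol, C9=C10, C8 silyl ether)
Conditions: K2CO3, MeOH, 0 → 25 °C
Reagents that add atoms: none
Why: Methanolysis removes the acetate, while the triethylsilyl ether and the hindered C19 ester are stable to methanolic carbonate.

Step 12
Reactants: 16 C1 allylic alcohol with C9=C10 and C8 triethylsilyl ether; 17 diiodomethane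
Product: 18 9,10-methano compound: cyclopropane across C9–C10 with C20 cis to the C1 hydroxyl and trans to H5, C8 triethylsilyl ether and C19 methyl ester unchanged
Conditions: Et2Zn (3 equiv), CH2I2 (5 equiv), CH2Cl2, −15 → 25 °C
Reagents that add atoms: none
Why: Et2Zn first turns the C1 hydroxyl into a zinc alkoxide, which binds the iodomethylzinc species and holds it over the alkene face that carries O1 (hydroxyl-directed Simmons–Smith reaction, Furukawa variant). Methylene is then passed to C9=C10 in a single concerted, butterfly-type event, so C10–C20 and C9–C20 form together and the three-membered ring closes by a cheletropic [2+1] addition, necessarily cis-fused to ring B. Both new stereocentres, C10 and C9, are dictated by the C1 carbinol: C20 ends up cis to O1 and therefore trans to H5 and cis to C19, as the target requires. Only facial selectivity is needed; it is secured by intramolecular delivery from the alkoxide, by the non-coordinating silyl ether at C8 shielding the other face, and by the absence of any second alkene. The closest known reaction type is the directed cyclopropanation of cyclic allylic alcohols, which tolerates trisubstituted alkenes and esters.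

Step 13
Reactants: 18 9,10-methano alcohol
Product: 19 C1 tert-butyldimethylsilyl ether of 18 (C8 triethylsilyl ether retained)
Conditions: t-BuMe2SiOTf, 2,6-lutidine, CH2Cl2, −78 → 0 °C
Reagents that add atoms: tert-butyldimethylsilyl trifluoromethanesulfonate, CC(C)(C)[Si](C)(C)OS(=O)(=O)C(F)(F)F
Why: A silyl triflate with a hindered base silylates the congested C1 carbinol, giving an ether that survives mild acid, dissolving metal, cuprate and the titanium reagent and is removed by fluoride at the end.

Step 14
Reactants: 19 bis-silyl ether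
Product: 20 C8 alcohol with C1 tert-butyldimethylsilyl ether (9,10-methano skeleton)
Conditions: PPTS (cat.), MeOH/CH2Cl2, 0 °C
Reagents that add atoms: none
Why: Mild acid methanolysis cleaves a triethylsilyl ether far faster than a hindered tert-butyldimethylsilyl ether.

Step 15
Reactants: 20 C8 alcohol
Product: 21 C8 cyclopropyl ketone (9,10-methano, C1 tert-butyldimethylsilyl ether, C19 methyl ester)
Conditions: Dess–Martin periodinane, NaHCO3, CH2Cl2, 25 °C
Reagents that add atoms: none
Why: Dess–Martin oxidation under buffered, neutral conditions gives the ketone without opening the cyclopropylcarbinyl system.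

Step 16
Reactants: 21 C8 cyclopropyl ketone
Product: 23 Mannich base: C8 ketone with CH2NMe2 on C9 and the C20 methyl on C10 (C9 configuration immaterial), via lithium enolate 22 (not isolated)
Conditions: Li (2.1 equiv), t-BuOH (1.0 equiv), NH3(l)/THF, −78 °C; evaporate NH3; H2C=NMe2+ I−, THF, −78 → 0 °C
Reagents that add atoms: dimethyl(methylidene)ammonium iodide, C[N+](C)=C.[I-]
Why: Electron transfer to the ketone cleaves the cyclopropane bond that overlaps the carbonyl π system (C9–C20), leaving C20 as the methyl on C10 after protonation and a regiodefined C8–C9 lithium enolate, which the iminium salt aminomethylates at C9 (Mannich reaction).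

Step 17
Reactants: 23 Mannich base
Product: 25 exocyclic enone: C8 ketone with C9=C11H2 (C1 tert-butyldimethylsilyl ether, C19 methyl ester, C20 methyl), via methiodide 24 (not isolated)
Conditions: MeI, CH2Cl2/MeOH, 25 °C; then NaHCO3 (aq), 25 °C
Reagents that add atoms: none
Why: N-Methylation and Hofmann-type β-elimination of trimethylamine give the α-methylene ketone, which also removes the C9 centre of 23.

Step 18
Reactants: 26 prop-2-yn-1-ol
Product: 27 (E)-3-iodo-2-methylprop-2-en-1-ol
Conditions: Me3Al (3 equiv), Cp2ZrCl2 (0.25 equiv), CH2Cl2, 0 → 25 °C; then I2, THF, −30 °C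
Reagents that add atoms: trimethylaluminium, C[Al](C)C; iodine, II
Why: Negishi carboalumination adds CH3 and Al syn across the alkyne with methyl on the internal carbon, and iodinolysis with retention gives the E iodoalkene that becomes C12=C13.

Step 19
Reactants: 27 (E)-3-iodo-2-methylprop-2-en-1-ol
Product: 28 (E)-3-iodo-2-methylprop-2-enal
Conditions: MnO2, CH2Cl2, 25 °C
Reagents that add atoms: none
Why: MnO2 oxidises the allylic alcohol selectively and leaves the vinyl iodide and its geometry untouched.

Step 20
Reactants: 28 (E)-3-iodo-2-methylprop-2-enal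
Product: 29 (E)-1-iodo-2-methylbuta-1,3-diene (kept as an ethereal solution)
Conditions: Ph3PCH3Br, KN(SiMe3)2, THF, −78 → 0 °C
Reagents that add atoms: methyltriphenylphosphonium bromide, C[P+](c1ccccc1)(c1ccccc1)c1ccccc1.[Br-]
Why: Wittig methylenation of the enal installs the terminal C14=C15 alkene without affecting the trisubstituted double bond.

Step 21
Reactants: 25 exocyclic enone; 29 (E)-1-iodo-2-methylbuta-1,3-diene
Product: 33 C8 ketone carrying the (2E)-3-methylpenta-2,4-dienyl chain on C9 cis to C20 (H9 cis to H5; C1 tert-butyldimethylsilyl ether), via dienyllithium 30 (not isolated), via lithium cuprate 31 (not isolated), via lithium enolate 32 (not isolated)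
Conditions: t-BuLi (2 equiv per 29), Et2O, −78 °C; CuI (0.5 equiv per 29), −78 → −40 °C; then 25, THF, −78 °C; AcOH/THF, −78 °C
Reagents that add atoms: none
Why: Iodine–lithium exchange with retention and Gilman cuprate 1,4-addition to the unhindered exocyclic CH2 form C11–C12, and the resulting C8–C9 enolate should be protonated kinetically on the face of H5, anti to the axial C20 methyl on the neighbouring C10 (axial protonation), which sets C9.

Step 22
Reactants: 33 C8 ketone with side chain
Product: 34 methyl (1S,4R,5S,9R,10S,12E)-1-(tert-butyldimethylsilyloxy)labda-8(17),12,14-trien-19-oate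
Conditions: Zn, CH2Br2, TiCl4, THF/CH2Cl2, 0 → 25 °C
Reagents that add atoms: dibromomethane, BrCBr
Why: Takai–Lombardo methylenation converts the hindered C8 ketone into the exocyclic alkene under non-basic conditions, so the C9 α-centre does not epimerise and the esters are not attacked.

Step 23
Reactants: 34 methyl 1-(tert-butyldimethylsilyloxy)labda-8(17),12,14-trien-19-oate
Product: 35 methyl (1S,4R,5S,9R,10S,12E)-1-hydroxylabda-8(17),12,14-trien-19-oate
Conditions: Bu4NF, THF, 40 °C
Reagents that add atoms: none
Why: Fluoride cleaves the Si–O bond at C1 without touching the ester or the triene, which an acidic deprotection could isomerise.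

Step 24
Reactants: 35 methyl 1-hydroxylabda-8(17),12,14-trien-19-oate
Product: 36 methyl (1S,4R,5S,9R,10S,12E)-1-acetoxylabda-8(17),12,14-trien-19-oate (CNP0235031.1)
Conditions: Ac2O, DMAP, pyridine, 40 °C
Reagents that add atoms: acetic anhydride, CC(=O)OC(C)=O
Why: DMAP-catalysed acylation of the hindered secondary C1 alcohol gives the acetate and completes the target.

Compound list
1 | methyl 2-(4-methoxyphenyl)acetate | COC(=O)Cc1ccc(OC)cc1 | starting material
2 | methyl 2-(4-methoxyphenyl)propanoate (racemic) | COC(=O)C(C)c1ccc(OC)cc1 | intermediate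
3 | tert-butyl prop-2-enoate (tert-butyl acrylate) | C=CC(=O)OC(C)(C)C | starting material
4 | 5-tert-butyl 1-methyl 2-(4-methoxyphenyl)-2-methylpentanedioate (racemic) | COC(=O)C(C)(CCC(=O)OC(C)(C)C)c1ccc(OC)cc1 | intermediate
5 | 5-methoxy-4-(4-methoxyphenyl)-4-methyl-5-oxopentanoic acid (racemic) | COC(=O)C(C)(CCC(=O)O)c1ccc(OC)cc1 | intermediate (not isolated)
6 | methyl 5-chloro-2-(4-methoxyphenyl)-2-methyl-5-oxopentanoate (racemic) | COC(=O)C(C)(CCC(=O)Cl)c1ccc(OC)cc1 | intermediate (not isolated)
7 | methyl 6-methoxy-1-methyl-4-oxo-1,2,3,4-tetrahydronaphthalene-1-carboxylate (racemic) | COc1ccc2c(c1)C(=O)CCC2(C)C(=O)OC | intermediate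
8 | methyl (1R,4S)-4-hydroxy-6-methoxy-1-methyl-1,2,3,4-tetrahydronaphthalene-1-carboxylate | COc1ccc2c(c1)[C@@H](O)CC[C@@]2(C)C(=O)OC | intermediate
9 | (1R,4S)-4-hydroxy-6-methoxy-1-methyl-1,2,3,4-tetrahydronaphthalene-1-carboxylic acid | COc1ccc2c(c1)[C@@H](O)CC[C@@]2(C)C(=O)O | intermediate
10 | (1R,4S)-4-hydroxy-6-methoxy-1-methyl-1,2,3,4,5,8-hexahydronaphthalene-1-carboxylic acid (dienol ether; C5=C10 and C7=C8) | COC1=CCC2=C(C1)[C@@H](O)CC[C@@]2(C)C(=O)O | intermediate (not isolated)
11 | (1R,4S,8aS)-4-hydroxy-1-methyl-6-oxo-1,2,3,4,6,7,8,8a-octahydronaphthalene-1-carboxylic acid | O=C1CC[C@H]2C(=C1)[C@@H](O)CC[C@@]2(C)C(=O)O | intermediate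
12 | methyl (1R,4S,8aS)-4-hydroxy-1-methyl-6-oxo-1,2,3,4,6,7,8,8a-octahydronaphthalene-1-carboxylate | O=C1CC[C@H]2C(=C1)[C@@H](O)CC[C@@]2(C)C(=O)OC | intermediate
13 | methyl (1R,4S,8aS)-4-acetoxy-1-methyl-6-oxo-1,2,3,4,6,7,8,8a-octahydronaphthalene-1-carboxylate | O=C1CC[C@H]2C(=C1)[C@@H](OC(C)=O)CC[C@@]2(C)C(=O)OC | intermediate
14 | methyl (1R,4S,6S,8aS)-4-acetoxy-6-hydroxy-1-methyl-1,2,3,4,6,7,8,8a-octahydronaphthalene-1-carboxylate | O[C@H]1CC[C@H]2C(=C1)[C@@H](OC(C)=O)CC[C@@]2(C)C(=O)OC | intermediate
15 | methyl (1R,4S,6S,8aS)-4-acetoxy-1-methyl-6-(triethylsilyloxy)-1,2,3,4,6,7,8,8a-octahydronaphthalene-1-carboxylate | CC[Si](CC)(CC)O[C@H]1CC[C@H]2C(=C1)[C@@H](OC(C)=O)CC[C@@]2(C)C(=O)OC | intermediate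
16 | methyl (1R,4S,6S,8aS)-4-hydroxy-1-methyl-6-(triethylsilyloxy)-1,2,3,4,6,7,8,8a-octahydronaphthalene-1-carboxylate (key-step precursor) | CC[Si](CC)(CC)O[C@H]1CC[C@H]2C(=C1)[C@@H](O)CC[C@@]2(C)C(=O)OC | intermediate
17 | diiodomethane | ICI | starting material
18 | 9,10-methano alcohol: C20 bridging C9 and C10 cis to the C1 hydroxyl, trans to H5; C8 triethylsilyl ether; C19 methyl ester (key-step product) | CC[Si](CC)(CC)O[C@H]1CC[C@H]2[C@@]3(C[C@H]13)[C@@H](O)CC[C@@]2(C)C(=O)OC | intermediate
19 | C1 tert-butyldimethylsilyl ether of 18 | CC[Si](CC)(CC)O[C@H]1CC[C@H]2[C@@]3(C[C@H]13)[C@@H](O[Si](C)(C)C(C)(C)C)CC[C@@]2(C)C(=O)OC | intermediate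
20 | 9,10-methano C8 alcohol with C1 tert-butyldimethylsilyl ether | O[C@H]1CC[C@H]2[C@@]3(C[C@H]13)[C@@H](O[Si](C)(C)C(C)(C)C)CC[C@@]2(C)C(=O)OC | intermediate
21 | 9,10-methano C8 ketone (cyclopropyl ketone) with C1 tert-butyldimethylsilyl ether | O=C1CC[C@H]2[C@@]3(C[C@H]13)[C@@H](O[Si](C)(C)C(C)(C)C)CC[C@@]2(C)C(=O)OC | intermediate
22 | lithium C8–C9 enolate with C20 methyl on C10 | C1=C(O[Li])CC[C@H]2[C@@]1(C)[C@@H](O[Si](C)(C)C(C)(C)C)CC[C@@]2(C)C(=O)OC | intermediate (not isolated)
23 | Mannich base: C8 ketone with CH2NMe2 on C9 (C9 undefined) | CN(C)CC1C(=O)CC[C@H]2[C@@]1(C)[C@@H](O[Si](C)(C)C(C)(C)C)CC[C@@]2(C)C(=O)OC | intermediate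
24 | trimethylammonium iodide (methiodide) of 23 | C[N+](C)(C)CC1C(=O)CC[C@H]2[C@@]1(C)[C@@H](O[Si](C)(C)C(C)(C)C)CC[C@@]2(C)C(=O)OC.[I-] | intermediate (not isolated)
25 | exocyclic enone: C8 ketone with C9=C11H2 | C=C1C(=O)CC[C@H]2[C@@]1(C)[C@@H](O[Si](C)(C)C(C)(C)C)CC[C@@]2(C)C(=O)OC | intermediate
26 | prop-2-yn-1-ol | C#CCO | starting material
27 | (E)-3-iodo-2-methylprop-2-en-1-ol | OC/C(C)=C/I | intermediate
28 | (E)-3-iodo-2-methylprop-2-enal | O=C/C(C)=C/I | intermediate
29 | (E)-1-iodo-2-methylbuta-1,3-diene | C=C/C(C)=C/I | intermediate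
30 | (E)-(2-methylbuta-1,3-dienyl)lithium | C=C/C(C)=C/[Li] | intermediate (not isolated)
31 | lithium bis[(E)-2-methylbuta-1,3-dienyl]cuprate | [Li+].C=C/C(C)=C/[Cu-]/C=C(C)/C=C | intermediate (not isolated)
32 | lithium C8–C9 enolate carrying the dienyl chain on C9 | C=C/C(C)=C/CC1=C(O[Li])CC[C@H]2[C@@]1(C)[C@@H](O[Si](C)(C)C(C)(C)C)CC[C@@]2(C)C(=O)OC | intermediate (not isolated)
33 | C8 ketone with (2E)-3-methylpenta-2,4-dienyl on C9 cis to C20 (methyl 1-(tert-butyldimethylsilyloxy)-8-oxo-17-norlabda-12,14-dien-19-oate) | C=C/C(C)=C/C[C@@H]1C(=O)CC[C@H]2[C@@]1(C)[C@@H](O[Si](C)(C)C(C)(C)C)CC[C@@]2(C)C(=O)OC | intermediate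
34 | methyl (1S,4R,5S,9R,10S,12E)-1-(tert-butyldimethylsilyloxy)labda-8(17),12,14-trien-19-oate | C=C/C(C)=C/C[C@@H]1C(=C)CC[C@H]2[C@@]1(C)[C@@H](O[Si](C)(C)C(C)(C)C)CC[C@@]2(C)C(=O)OC | intermediate
35 | methyl (1S,4R,5S,9R,10S,12E)-1-hydroxylabda-8(17),12,14-trien-19-oate | C=C/C(C)=C/C[C@@H]1C(=C)CC[C@H]2[C@@]1(C)[C@@H](O)CC[C@@]2(C)C(=O)OC | intermediate
36 | methyl (1S,4R,5S,9R,10S,12E)-1-acetoxylabda-8(17),12,14-trien-19-oate | C=C/C(C)=C/C[C@@H]1C(=C)CC[C@H]2[C@@]1(C)[C@@H](OC(C)=O)CC[C@@]2(C)C(=O)OC | target

Total step count: 24 (21 in the main line, 3 for iododiene 29).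
Longest linear sequence: 21 steps (steps 1–17 and 21–24).

Steps most likely to fail

Step 6. The benzylic C1–O bond may be cleaved reductively if the alkoxide is not fully formed. More seriously, the γ-protonation that sets C5 may show poor facial selectivity, because the two ring-A chair forms (ester axial with O1 equatorial, or methyl axial with O1 axial) differ little in energy. Fallback: starting from 11 as the C5 epimer mixture, O1 and C19 are joined with EDC·HCl/DMAP to the bridged lactone F1. Its boat-shaped ring A removes the C1 conformational term, and C5 is then equilibrated with DBU, where the ring-B carbon C6 should prefer the side of the lactone bridge. Luche reduction gives the allylic alcohol lactone F2 and Et3SiCl/imidazole gives the silyl ether lactone F3. NaOMe/MeOH then opens the lactone to the methyl ester and free C1 hydroxyl, which rejoins the route at 16.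

Step 21. The enolate protonation at C9 may show poor facial selectivity, or the dienyl cuprate may decompose before it adds. Fallback: starting from 21, the reduction of step 16 is repeated, but enolate 22 is C-alkylated directly with (E)-5-bromo-3-methylpenta-1,3-diene F4 (from commercial 3-methylpenta-1,4-dien-3-ol and PBr3 with allylic transposition). The electrophile should enter anti to C20 and give the C9-epimeric ketone F5. NaOMe/MeOH then equilibrates C9, the desired epimer is separated and F5 is recycled; the route is rejoined at 33.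

Step 16. The regiodefined enolate may be lost by proton transfer before the iminium salt reacts, giving the plain ketone. Fallback: starting from 21, the reduction mixture is freed of ammonia and quenched with Me3SiCl/Et3N to give the isolable trimethylsilyl enol ether F6. This is aminomethylated with the same iminium iodide in CH2Cl2 (Mukaiyama–Mannich type), which rejoins the route at 23.

Further compounds
F1 | step 6 | bridged lactone of 11 (O1 acylated by C19; C8 enone, C9=C10) | O=C1CC[C@H]2C(=C1)[C@@H]3CC[C@@]2(C)C(=O)O3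
F2 | step 6 | C8 allylic alcohol of the bridged lactone (hydroxyl cis to H5) | O[C@H]1CC[C@H]2C(=C1)[C@@H]3CC[C@@]2(C)C(=O)O3
F3 | step 6 | C8 triethylsilyl ether of the bridged lactone | CC[Si](CC)(CC)O[C@H]1CC[C@H]2C(=C1)[C@@H]3CC[C@@]2(C)C(=O)O3
F4 | step 21 | (E)-5-bromo-3-methylpenta-1,3-diene | C=C/C(C)=C/CBr
F5 | step 21 | C9 epimer of 33 (side chain trans to C20) | C=C/C(C)=C/C[C@H]1C(=O)CC[C@H]2[C@@]1(C)[C@@H](O[Si](C)(C)C(C)(C)C)CC[C@@]2(C)C(=O)OC
F6 | step 16 | trimethylsilyl enol ether of the C8 ketone (C8=C9, C20 methyl on C10) | C1=C(O[Si](C)(C)C)CC[C@H]2[C@@]1(C)[C@@H](O[Si](C)(C)C(C)(C)C)CC[C@@]2(C)C(=O)OC
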